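**Plan**

1. Numbering: C1 (OMe), C2=C3 (C3 bears C7H2OBz), C4 (OH), C5 (OBz), C6 (OH). The retrosynthesis cuts the C7 ester and the C3–C7 bond (back to a C3 ketone through its C2=C3 enol triflate), then the ring bond C1–C2.
2. Enabling feature: the oxygens on ring carbons C1, C6, C5 and C4 are trans, trans, cis, which is C1 to C4 of methyl α-D-altropyranoside. The cyclohexene is that pyranose ring with O5 exchanged for C2, so the methyl ether can be the glycosidic methoxyl itself.
3. Forward: methyl 4,6-O-benzylidene-α-D-glucopyranoside → 2,3-anhydro-alloside → 2-O-naphthylmethyl altroside → 3-O-benzoate → 6-iodide, 4-O-silyl ether, 5-ene. The pyranose is the only ring up to here.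
4. The single ring-forming event is the Ti(OiPr)Cl3 rearrangement of that enol ether: C1–O5 breaks, C1–C2 forms, the cyclohexanone closes and the methoxyl stays on C1.
5. C7 is then joined by enol triflation toward C2 and Stille hydroxymethylation. Benzoylation and removal of the naphthylmethyl and silyl groups finish the route.
6. Stereochemistry: C4 is glucose C4. C5 and C6 come from inversion of sugar C3 (epoxide closure) and sugar C2 (trans-diaxial opening). C1 is the α-anomeric centre, retained in the rearrangement.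

Key step: step 9

Remark: methyl 4,6-O-benzylidene-α-D-glucopyranoside is a catalogue compound and is taken as the carbohydrate starting material. Sugars carry carbohydrate numbering and carbocycles the numbering above. With the carbocycle drawn flat and C1→C2→C3 running anticlockwise, α means below and β above the plane. The target is 1α-OMe, 4α-OH, 5α-OBz, 6β-OH, that is (1S,4R,5R,6R).

**Route**

Step 1
Reactants: 1 methyl 4,6-O-benzylidene-α-D-glucopyranoside
Product: 2 methyl 4,6-O-benzylidene-2,3-di-O-(p-tolylsulfonyl)-α-D-glucopyranoside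
Conditions: TsCl (3 equiv), pyridine, DMAP (cat.), 50 °C
Reagents that add atoms: p-toluenesulfonyl chloride, Cc1ccc(cc1)S(=O)(=O)Cl
Why: Sulfonylation of both secondary hydroxyls with a sulfonyl chloride in pyridine is routine on this acetal-locked diol and prepares the epoxide closure without touching a stereocentre.

Step 2
Reactants: 2 methyl 4,6-O-benzylidene-2,3-di-O-(p-tolylsulfonyl)-α-D-glucopyranoside
Product: 4 methyl 2,3-anhydro-4,6-O-benzylidene-α-D-allopyranoside, via sodium 2-alkoxide of the 3-O-tosylate 3 (not isolated)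
Conditions: NaOMe, MeOH–CH2Cl2, reflux
Reagents that add atoms: none
Why: Methoxide attacks sulfur of the more exposed 2-O-sulfonate, and the released O2 alkoxide displaces the 3-tosylate from the α face in an intramolecular Williamson-type SN2 closure, so sugar C3 is inverted and the oxirane is allo.

Step 3
Reactants: 4 methyl 2,3-anhydro-4,6-O-benzylidene-α-D-allopyranoside; 5 2-naphthylmethanol
Product: 6 methyl 4,6-O-benzylidene-2-O-(2-naphthylmethyl)-α-D-altropyranoside
Conditions: NaH (1.2 equiv), 5 (5 equiv), 1,4-dioxane, 100 °C; then H2O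
Reagents that add atoms: 2-naphthylmethanol (5), OCc1ccc2ccccc2c1
Why: Alkoxide opening of the rigid oxirane follows the Fürst–Plattner rule, so attack at C2 from the β face should give the trans-diaxial altro product, inverting C2 and leaving the C3 oxygen on the α face.

Step 4
Reactants: 6 methyl 4,6-O-benzylidene-2-O-(2-naphthylmethyl)-α-D-altropyranoside; 7 benzoyl chloride
Product: 8 methyl 3-O-benzoyl-4,6-O-benzylidene-2-O-(2-naphthylmethyl)-α-D-altropyranoside
Conditions: BzCl, pyridine, DMAP (cat.), CH2Cl2, 0 °C → rt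
Reagents that add atoms: benzoyl chloride (7), O=C(Cl)c1ccccc1
Why: DMAP-catalysed acylation of the only free hydroxyl installs the benzoate that the target keeps at C5.

Step 5
Reactants: 8 methyl 3-O-benzoyl-4,6-O-benzylidene-2-O-(2-naphthylmethyl)-α-D-altropyranoside
Product: 9 methyl 3-O-benzoyl-2-O-(2-naphthylmethyl)-α-D-altropyranoside
Conditions: AcOH–H2O (4:1), 60 °C
Reagents that add atoms: none
Why: Acid hydrolysis of the benzylidene acetal frees O4 and O6 while the benzoate, the naphthylmethyl ether and the methyl glycoside hold, and the acidic medium disfavours O3→O4 acyl migration.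

Step 6
Reactants: 9 methyl 3-O-benzoyl-2-O-(2-naphthylmethyl)-α-D-altropyranoside
Product: 10 methyl 3-O-benzoyl-6-deoxy-6-iodo-2-O-(2-naphthylmethyl)-α-D-altropyranoside
Conditions: I2, PPh3, imidazole, toluene, 60 °C
Reagents that add atoms: iodine, II
Why: The Garegg–Samuelsson iodination (Appel-type, through an alkoxyphosphonium ion) is selective for the primary hydroxyl and substitutes at C6, which is not a stereocentre.

Step 7
Reactants: 10 methyl 3-O-benzoyl-6-deoxy-6-iodo-2-O-(2-naphthylmethyl)-α-D-altropyranoside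
Product: 11 methyl 3-O-benzoyl-4-O-(tert-butyldimethylsilyl)-6-deoxy-6-iodo-2-O-(2-naphthylmethyl)-α-D-altropyranoside
Conditions: TBSOTf, 2,6-lutidine, CH2Cl2, 0 °C
Reagents that add atoms: tert-butyldimethylsilyl trifluoromethanesulfonate, CC(C)(C)[Si](C)(C)OS(=O)(=O)C(F)(F)F
Why: A silyl triflate with a hindered pyridine base silylates the secondary O4 quickly at low temperature and generates no alkoxide that could move the neighbouring benzoate.

Step 8
Reactants: 11 methyl 3-O-benzoyl-4-O-(tert-butyldimethylsilyl)-6-deoxy-6-iodo-2-O-(2-naphthylmethyl)-α-D-altropyranoside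
Product: 12 methyl 3-O-benzoyl-4-O-(tert-butyldimethylsilyl)-6-deoxy-2-O-(2-naphthylmethyl)-α-D-arabino-hex-5-enopyranoside
Conditions: DBU, DMF, 80 °C
Reagents that add atoms: none
Why: E2 dehydrohalogenation of the primary iodide by the amidine base can only remove H5, which gives the exocyclic enol ether and deletes the C5 stereocentre as planned, while ester and silyl ether survive.

Step 9
Reactants: 12 methyl 3-O-benzoyl-4-O-(tert-butyldimethylsilyl)-6-deoxy-2-O-(2-naphthylmethyl)-α-D-arabino-hex-5-enopyranoside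
Product: 14 5α-benzoyloxy-1α-methoxy-6β-(2-naphthylmethoxy)-4α-(tert-butyldimethylsilyloxy)cyclohexan-3-one, via ring-opened oxocarbenium titanium enolate 13 (not isolated)
Conditions: Ti(OiPr)Cl3 (2 equiv, from TiCl4 and Ti(OiPr)4 3:1), CH2Cl2, −78 °C; then aq. NaHCO3
Reagents that add atoms: none
Why: The Lewis acid binds the enol-ether ring oxygen O5 and the endocyclic C1–O5 bond ionises, leaving a methoxy-stabilised oxocarbenium ion at C1 tethered to the titanium enolate of the C5 ketone (13). The enolate carbon (sugar C6, target C2) then adds to C1 in an intramolecular Mukaiyama-type aldol addition, which forms the C1–C2 bond and the cyclohexanone. The closest known reaction is the triisobutylaluminium- or Ti(OiPr)Cl3-promoted rearrangement of ether-protected methyl hex-5-enopyranosides to carbocycles with retention of the aglycon, in contrast to the mercury-mediated Ferrier carbocyclisation, which loses it. The ring closes in the 6-(enolendo)-exo-trig mode, since the enolate double bond lies inside the new ring (the product is a ring ketone) and the C=O+ bond outside it. The one new stereocentre, C1, is controlled by the contact ion pair: the enolate should reclose on the face the ring oxygen has just left, so the methoxyl stays α and trans to the C6 ether. The step needs endocyclic rather than exocyclic C–O cleavage and survival of the acid-sensitive groups; the ether (not an ester) at O2 keeps the oxocarbenium ion accessible, and at −78 °C benzoate, silyl ether and naphthylmethyl ether should be inert.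

Step 10
Reactants: 14 5α-benzoyloxy-1α-methoxy-6β-(2-naphthylmethoxy)-4α-(tert-butyldimethylsilyloxy)cyclohexan-3-one
Product: 16 5α-benzoyloxy-1α-methoxy-6β-(2-naphthylmethoxy)-4α-(tert-butyldimethylsilyloxy)cyclohex-2-en-3-yl trifluoromethanesulfonate, via lithium C2-C3 enolate 15 (not isolated)
Conditions: LiN(SiMe3)2, THF, −78 °C; then N-(5-chloro-2-pyridyl)triflimide (Comins' reagent), −78 °C
Reagents that add atoms: N-(5-chloropyridin-2-yl)bis(trifluoromethanesulfonyl)imide, FC(F)(F)S(=O)(=O)N(c1ccc(Cl)cn1)S(=O)(=O)C(F)(F)F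
Why: Kinetic deprotonation by the hindered amide at −78 °C should take a proton of the C2 methylene and not the shielded C4 methine beside the silyl ether, and fast O-sulfonylation traps the enolate before methoxide can leave C1 by E1cB, so this regioselective enol triflate formation fixes the C2=C3 bond and leaves C4 unepimerised.

Step 11
Reactants: 16 5α-benzoyloxy-1α-methoxy-6β-(2-naphthylmethoxy)-4α-(tert-butyldimethylsilyloxy)cyclohex-2-en-3-yl trifluoromethanesulfonate; 17 (tributylstannyl)methanol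
Product: 18 3-(hydroxymethyl)-1α-methoxy-6β-(2-naphthylmethoxy)-4α-(tert-butyldimethylsilyloxy)cyclohex-2-en-5α-yl benzoate
Conditions: Pd(PPh3)4 (10 mol %), LiCl (3 equiv), 1,4-dioxane, 90 °C
Reagents that add atoms: (tributylstannyl)methanol (17), CCCC[Sn](CCCC)(CCCC)CO
Why: In this Stille coupling zerovalent palladium inserts into the C3–OTf bond, chloride assists transfer of the hydroxymethyl group from tin, and reductive elimination forms C3–C7 without moving the alkene or touching a stereocentre.

Step 12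
Reactants: 18 3-(hydroxymethyl)-1α-methoxy-6β-(2-naphthylmethoxy)-4α-(tert-butyldimethylsilyloxy)cyclohex-2-en-5α-yl benzoate; 7 benzoyl chloride
Product: 19 3-(benzoyloxymethyl)-1α-methoxy-6β-(2-naphthylmethoxy)-4α-(tert-butyldimethylsilyloxy)cyclohex-2-en-5α-yl benzoate
Conditions: BzCl, pyridine, DMAP (cat.), CH2Cl2, 0 °C
Reagents that add atoms: benzoyl chloride (7), O=C(Cl)c1ccccc1
Why: Pyridine/DMAP acylation of the unhindered primary allylic alcohol installs the second benzoate under conditions that should not shift the O4 silyl group.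

Step 13
Reactants: 19 3-(benzoyloxymethyl)-1α-methoxy-6β-(2-naphthylmethoxy)-4α-(tert-butyldimethylsilyloxy)cyclohex-2-en-5α-yl benzoate
Product: 20 3-(benzoyloxymethyl)-6β-hydroxy-1α-methoxy-4α-(tert-butyldimethylsilyloxy)cyclohex-2-en-5α-yl benzoate
Conditions: DDQ, CH2Cl2–pH 7 phosphate buffer (10:1), rt
Reagents that add atoms: none
Why: DDQ removes a hydride from the electron-rich 2-naphthylmethyl ether (oxidative arylmethyl ether cleavage) and water hydrolyses the resulting oxocarbenium ion, while the electron-poor alkene, benzoates, silyl ether and methyl ether should stay and the buffer guards against acyl migration.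

Step 14
Reactants: 20 3-(benzoyloxymethyl)-6β-hydroxy-1α-methoxy-4α-(tert-butyldimethylsilyloxy)cyclohex-2-en-5α-yl benzoate
Product: 21 (1S,4R,5R,6R)-5-benzoyloxy-3-(benzoyloxymethyl)-4,6-dihydroxy-1-methoxycyclohex-2-ene
Conditions: HF·pyridine, THF–pyridine, 0 °C → rt; neutral work-up
Reagents that add atoms: none
Why: Fluoride-driven desilylation under weakly acidic HF·pyridine conditions frees O4 without forming the alkoxide that would trigger benzoyl migration from O5 to O4 or O6.

**Compound list**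

1 | methyl 4,6-O-benzylidene-α-D-glucopyranoside | CO[C@H]1O[C@@H]2CO[C@@H](c3ccccc3)O[C@H]2[C@H](O)[C@H]1O | starting material
2 | methyl 4,6-O-benzylidene-2,3-di-O-(p-tolylsulfonyl)-α-D-glucopyranoside | CO[C@H]1O[C@@H]2CO[C@@H](c3ccccc3)O[C@H]2[C@H](OS(=O)(=O)c2ccc(C)cc2)[C@H]1OS(=O)(=O)c1ccc(C)cc1 | intermediate
3 | sodium 2-alkoxide of methyl 4,6-O-benzylidene-3-O-(p-tolylsulfonyl)-α-D-glucopyranoside | CO[C@H]1O[C@@H]2CO[C@@H](c3ccccc3)O[C@H]2[C@H](OS(=O)(=O)c2ccc(C)cc2)[C@H]1[O-].[Na+] | intermediate (not isolated)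
4 | methyl 2,3-anhydro-4,6-O-benzylidene-α-D-allopyranoside | CO[C@H]1O[C@@H]2CO[C@@H](c3ccccc3)O[C@H]2[C@H]4O[C@@H]14 | intermediate
5 | 2-naphthylmethanol | OCc1ccc2ccccc2c1 | starting material
6 | methyl 4,6-O-benzylidene-2-O-(2-naphthylmethyl)-α-D-altropyranoside | CO[C@H]1O[C@@H]2CO[C@@H](c3ccccc3)O[C@H]2[C@@H](O)[C@@H]1OCc1ccc2ccccc2c1 | intermediate
7 | benzoyl chloride | O=C(Cl)c1ccccc1 | starting material
8 | methyl 3-O-benzoyl-4,6-O-benzylidene-2-O-(2-naphthylmethyl)-α-D-altropyranoside | CO[C@H]1O[C@@H]2CO[C@@H](c3ccccc3)O[C@H]2[C@@H](OC(=O)c2ccccc2)[C@@H]1OCc1ccc2ccccc2c1 | intermediate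
9 | methyl 3-O-benzoyl-2-O-(2-naphthylmethyl)-α-D-altropyranoside | CO[C@H]1O[C@H](CO)[C@@H](O)[C@@H](OC(=O)c2ccccc2)[C@@H]1OCc1ccc2ccccc2c1 | intermediate
10 | methyl 3-O-benzoyl-6-deoxy-6-iodo-2-O-(2-naphthylmethyl)-α-D-altropyranoside | CO[C@H]1O[C@H](CI)[C@@H](O)[C@@H](OC(=O)c2ccccc2)[C@@H]1OCc1ccc2ccccc2c1 | intermediate
11 | methyl 3-O-benzoyl-4-O-(tert-butyldimethylsilyl)-6-deoxy-6-iodo-2-O-(2-naphthylmethyl)-α-D-altropyranoside | CO[C@H]1O[C@H](CI)[C@@H](O[Si](C)(C)C(C)(C)C)[C@@H](OC(=O)c2ccccc2)[C@@H]1OCc1ccc2ccccc2c1 | intermediate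
12 | methyl 3-O-benzoyl-4-O-(tert-butyldimethylsilyl)-6-deoxy-2-O-(2-naphthylmethyl)-α-D-arabino-hex-5-enopyranoside | CO[C@H]1OC(=C)[C@@H](O[Si](C)(C)C(C)(C)C)[C@@H](OC(=O)c2ccccc2)[C@@H]1OCc1ccc2ccccc2c1 | intermediate (key-step precursor)
13 | ring-opened C1 methoxy-oxocarbenium ion tethered to the trichloro(isopropoxy)titanate enolate of the C5 ketone (sugar numbering) | C[O+]=C[C@@H](OCc1ccc2ccccc2c1)[C@H](OC(=O)c1ccccc1)[C@H](O[Si](C)(C)C(C)(C)C)C(=C)O[Ti-](Cl)(Cl)(Cl)OC(C)C | intermediate (not isolated)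
14 | 5α-benzoyloxy-1α-methoxy-6β-(2-naphthylmethoxy)-4α-(tert-butyldimethylsilyloxy)cyclohexan-3-one | CO[C@H]1CC(=O)[C@@H](O[Si](C)(C)C(C)(C)C)[C@@H](OC(=O)c2ccccc2)[C@@H]1OCc1ccc2ccccc2c1 | intermediate (key-step product)
15 | lithium C2=C3 enolate of ketone 14 | CO[C@H]1C=C([O-])[C@@H](O[Si](C)(C)C(C)(C)C)[C@@H](OC(=O)c2ccccc2)[C@@H]1OCc1ccc2ccccc2c1.[Li+] | intermediate (not isolated)
16 | 5α-benzoyloxy-1α-methoxy-6β-(2-naphthylmethoxy)-4α-(tert-butyldimethylsilyloxy)cyclohex-2-en-3-yl trifluoromethanesulfonate | CO[C@H]1C=C(OS(=O)(=O)C(F)(F)F)[C@@H](O[Si](C)(C)C(C)(C)C)[C@@H](OC(=O)c2ccccc2)[C@@H]1OCc1ccc2ccccc2c1 | intermediate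
17 | (tributylstannyl)methanol | CCCC[Sn](CCCC)(CCCC)CO | starting material
18 | 3-(hydroxymethyl)-1α-methoxy-6β-(2-naphthylmethoxy)-4α-(tert-butyldimethylsilyloxy)cyclohex-2-en-5α-yl benzoate | CO[C@H]1C=C(CO)[C@@H](O[Si](C)(C)C(C)(C)C)[C@@H](OC(=O)c2ccccc2)[C@@H]1OCc1ccc2ccccc2c1 | intermediate
19 | 3-(benzoyloxymethyl)-1α-methoxy-6β-(2-naphthylmethoxy)-4α-(tert-butyldimethylsilyloxy)cyclohex-2-en-5α-yl benzoate | CO[C@H]1C=C(COC(=O)c2ccccc2)[C@@H](O[Si](C)(C)C(C)(C)C)[C@@H](OC(=O)c2ccccc2)[C@@H]1OCc1ccc2ccccc2c1 | intermediate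
20 | 3-(benzoyloxymethyl)-6β-hydroxy-1α-methoxy-4α-(tert-butyldimethylsilyloxy)cyclohex-2-en-5α-yl benzoate | CO[C@H]1C=C(COC(=O)c2ccccc2)[C@@H](O[Si](C)(C)C(C)(C)C)[C@@H](OC(=O)c2ccccc2)[C@@H]1O | intermediate
21 | (1S,4R,5R,6R)-5-benzoyloxy-3-(benzoyloxymethyl)-4,6-dihydroxy-1-methoxycyclohex-2-ene | CO[C@H]1C=C(COC(=O)c2ccccc2)[C@@H](O)[C@@H](OC(=O)c2ccccc2)[C@@H]1O | target

**Step count**

Total: 14 steps. Longest linear sequence: 14 steps (1 → 21).

**Steps most likely to fail**

Step 9. The ion pair may separate before reclosure, so that C1 is attacked from both faces; an unassisted aldol closure is expected to prefer the C1 oxygen trans to the C5 acyloxy group, the wrong sense. Exocyclic loss of the methoxyl or β-elimination of methanol from the product may also compete. The fallback sets out from 12 and comes back at 14, building the C1 oxygen after the ring instead of carrying it through: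
- Hg(OCOCF3)2 (cat.) in acetone–water should give, by Ferrier carbocyclisation with loss of methanol, 5α-benzoyloxy-1β-hydroxy-6β-(2-naphthylmethoxy)-4α-(tert-butyldimethylsilyloxy)cyclohexan-3-one F1, whose C1 configuration is immaterial.
- MsCl/Et3N should dehydrate it to 5α-benzoyloxy-6β-(2-naphthylmethoxy)-4α-(tert-butyldimethylsilyloxy)cyclohex-1-en-3-one F2.
- Conjugate borylation (CuCl cat., NaOtBu cat., Xantphos, B2pin2, MeOH, THF) anti to the C6 ether should give the 1α-(pinacolboryl) ketone F3.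
- NaBO3·4H2O oxidation with retention should give the 1α-hydroxy ketone F4.
- Methylation with MeOTf and 2,6-di-tert-butyl-4-methylpyridine then gives 14.

Step 10. Enolisation may run toward C4 and expel the C5 benzoate, or the desired enolate may lose the C1 methoxyl by E1cB before it is trapped. The fallback sets out from 14 and comes back at 19, avoiding any enolate:
- Takai–Lombardo methylenation (Zn, CH2Br2, TiCl4, THF–CH2Cl2), which spares benzoates, should give the 3-methylenecyclohexane F5.
- OsO4 (cat.)/NMO dihydroxylation from the open β face should give the 3β-hydroxy-3-(hydroxymethyl) diol F6.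
- Benzoylation of the primary hydroxyl only (BzCl, pyridine, −20 °C) should give the tertiary alcohol 7-benzoate F7.
- Dehydration with SOCl2/pyridine should give 19. Anti elimination can only use the α hydrogen on C2, because H4 is on the same face as the leaving group.

Step 11. Transfer of the hydroxymethyl group from tin to the hindered alkenylpalladium may be slow, leaving time for hydrolysis or reduction of the triflate. The fallback sets out from 16 and comes back at 18, taking C7 from carbon monoxide: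
- Palladium-catalysed formylation (CO 1 atm, Pd(PPh3)4, slow addition of Bu3SnH, THF, 50 °C) should give the cyclohex-2-ene-3-carbaldehyde F8.
- Luche reduction (NaBH4, CeCl3·7H2O, MeOH, −40 °C) should give 18 without touching the benzoate.

**Further compounds**

F1 | step 9 | 5α-benzoyloxy-1β-hydroxy-6β-(2-naphthylmethoxy)-4α-(tert-butyldimethylsilyloxy)cyclohexan-3-one | O[C@@H]1CC(=O)[C@@H](O[Si](C)(C)C(C)(C)C)[C@@H](OC(=O)c2ccccc2)[C@@H]1OCc1ccc2ccccc2c1
F2 | step 9 | 5α-benzoyloxy-6β-(2-naphthylmethoxy)-4α-(tert-butyldimethylsilyloxy)cyclohex-1-en-3-one | C1=CC(=O)[C@@H](O[Si](C)(C)C(C)(C)C)[C@@H](OC(=O)c2ccccc2)[C@@H]1OCc1ccc2ccccc2c1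
F3 | step 9 | 5α-benzoyloxy-6β-(2-naphthylmethoxy)-1α-(4,4,5,5-tetramethyl-1,3,2-dioxaborolan-2-yl)-4α-(tert-butyldimethylsilyloxy)cyclohexan-3-one | CC1(C)OB(OC1(C)C)[C@H]2CC(=O)[C@@H](O[Si](C)(C)C(C)(C)C)[C@@H](OC(=O)c3ccccc3)[C@@H]2OCc2ccc3ccccc3c2
F4 | step 9 | 5α-benzoyloxy-1α-hydroxy-6β-(2-naphthylmethoxy)-4α-(tert-butyldimethylsilyloxy)cyclohexan-3-one | O[C@H]1CC(=O)[C@@H](O[Si](C)(C)C(C)(C)C)[C@@H](OC(=O)c2ccccc2)[C@@H]1OCc1ccc2ccccc2c1
F5 | step 10 | 1α-methoxy-3-methylene-6β-(2-naphthylmethoxy)-4α-(tert-butyldimethylsilyloxy)cyclohexan-5α-yl benzoate | CO[C@H]1CC(=C)[C@@H](O[Si](C)(C)C(C)(C)C)[C@@H](OC(=O)c2ccccc2)[C@@H]1OCc1ccc2ccccc2c1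
F6 | step 10 | 3β-hydroxy-3-(hydroxymethyl)-1α-methoxy-6β-(2-naphthylmethoxy)-4α-(tert-butyldimethylsilyloxy)cyclohexan-5α-yl benzoate (expected C3 epimer; C3 is lost on dehydration) | CO[C@H]1C[C@@](O)(CO)[C@@H](O[Si](C)(C)C(C)(C)C)[C@@H](OC(=O)c2ccccc2)[C@@H]1OCc1ccc2ccccc2c1
F7 | step 10 | 3-(benzoyloxymethyl)-3β-hydroxy-1α-methoxy-6β-(2-naphthylmethoxy)-4α-(tert-butyldimethylsilyloxy)cyclohexan-5α-yl benzoate | CO[C@H]1C[C@@](O)(COC(=O)c2ccccc2)[C@@H](O[Si](C)(C)C(C)(C)C)[C@@H](OC(=O)c2ccccc2)[C@@H]1OCc1ccc2ccccc2c1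
F8 | step 11 | 3-formyl-1α-methoxy-6β-(2-naphthylmethoxy)-4α-(tert-butyldimethylsilyloxy)cyclohex-2-en-5α-yl benzoate | CO[C@H]1C=C(C=O)[C@@H](O[Si](C)(C)C(C)(C)C)[C@@H](OC(=O)c2ccccc2)[C@@H]1OCc1ccc2ccccc2c1
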